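The easy step came first: I set the impurity against the precatalyst, one against one, and took equal amounts as the zero of the scale.

| flask | substrate | precatalyst | impurity | temperature | remark | time |
|---|---|---|---|---|---|---|
| red | 0.19 M | 5.3 µM | 7.5 µM | 40 °C | the very flask that is asked about, followed so far |  |
| grey | 0.19 M | 5.3 µM | 7.5 µM | 46 °C | run made earlier |  |
| flask | 0.19 M | 5.3 µM | 7.5 µM | 40 °C |  | 80 min |

| run | time / min | product / % | substrate / % |
|---|---|---|---|
| red | 5.00 | 36.3 | 64.6 |
| red | 12.0 | 45.3 | 56.6 |
| red | 30.0 | 44.6 | 56.4 |
| red | 60.0 | 45.7 | 54.0 |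
| grey | 5.00 | 35.8 | 63.4 |
| grey | 12.0 | 40.4 | 57.6 |
| grey | 30.0 | 40.6 | 57.8 |
| grey | 60.0 | 39.4 | 60.6 |

(scatter of a reading: 1 percentage point)

- midnight: change nothing and wait 2.5 h more
- dusk: at 80 min raise the temperature by 20 K, then wait 2.5 h
- autumn: at 80 min take out 90 % of the product then present, then wait 2.5 h
- winter: at 80 min add precatalyst, 100 % of the amount charged, then wait 2.5 h

- product that was removed still counts
- what was read earlier has a scatter of 1 percentage point, one standard deviation
- additions bring no volume worth counting

* product, in percent of the substrate first charged, at 80 min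
* the option that brings most further product ("none" if no option brings more than 2 percentage points) (midnight / dusk / autumn / winter / none)
* product present, with what was taken out counted in, in percent of the substrate first charged, after dusk
* product present, with what was taken out counted in, in percent of the substrate first charged, after winter

impurity charged − precatalyst charged = 7.5 µM − 5.3 µM = 2.20 µM

I called this the impurity surplus, the impurity charged minus the precatalyst charged. If the impurity poisons catalyst one to one, a positive surplus means dead catalyst beside spare impurity.

Then I read the red flask as a ladder of times. On the shortest rung it ran fast, reaching 36.3 % product by 5.00 min. On the next it stopped: 45.3 % at 12.0 min and 45.7 % at 60.0 min, a difference of 0.4 percentage points against a scatter of 1 point, with 54.0 % substrate still read. That stop came earlier than the 80 min asked, so I expected the red flask to read about 45.7 % then. The grey flask read lower, at 39.4 %, so these curves left a shifted equilibrium possible as well.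

The longest rung is the 2.5 h of waiting. On the poisoning reading, a dose of fresh precatalyst first pays the surplus:

fresh catalyst = 100 % × 5.3 µM − 2.20 µM = 3.10 µM

At the early pace, 36.3 % in 5.00 min, scaled to that catalyst, I estimated the time for the remaining substrate:

54.0 % ÷ (early pace × fresh catalyst ÷ precatalyst charged) = 12.7 min

That is shorter than 2.5 h.

The forecast gave 45 % now, winter as best, 45 % after dusk and 96 % after winter. It favoured poisoning without certainty: “Waiting, heating or removing product then does nothing.”

The flask gave 45.6 %, and winter was best, bringing 54 points and reaching 100 %, while dusk stayed at 45.6 %. At 80.0 min the flask held 54.4 % substrate beside 0 % free enzyme, 0.354 % unfolded enzyme and 99.6 % spent catalyst. The surplus is 29.3 % of the impurity charged, and the impurity left stood at 30 %.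

    substrate + free enzyme → product + free enzyme, rate k1*[substrate]*[free enzyme]/(1 + ([substrate]/Km1) + ([substrate]/Ksi1)^2) (0.0854 M, 0.138 M, k = 3.35 × 10⁵ M⁻¹ min⁻¹, Ea = 22.0 kJ mol⁻¹)
    free enzyme → unfolded enzyme (k = 0.00274 min⁻¹, Ea = 283 kJ mol⁻¹)
    free enzyme + impurity → spent catalyst (k = 1.78 × 10⁵ M⁻¹ min⁻¹, Ea = 35.0 kJ mol⁻¹)
    precatalyst ⇌ free enzyme (K = 3.00, k = 1.47 min⁻¹, Ea = 78.0 kJ mol⁻¹, ΔH = 5.00 kJ mol⁻¹)
    (constants at 40 °C)

For the neighbour flask, charged with 2.10 µM precatalyst, the surplus is 5.40 µM, or 72.0 % of the impurity charged. The computed flask kept 72 % of its impurity and made 12.2 % product.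

The runs were computed with constants of no real substance; scatter was added.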